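## Retrosynthesis (overview)
1. Tuberatolide B comes from its aryl TIPS ether. The α,γ-disubstituted butenolide is closed last, by RCM of the 2-alkylacrylate ester of a secondary allylic alcohol. The C5 carbinol stereocentre comes from lipase resolution.
2. The (E)-trisubstituted alkene is made by B-alkyl Suzuki coupling of an alkyl-9-BBN (from a 2-vinylchromene) with an (E)-vinyl iodide (from carboalumination of a homopropargylic alcohol).
3. The chromene quaternary C–O stereocentre is set by Pd-catalysed asymmetric allylic alkylation (Trost AAA) of an o-vinylphenol with isoprene monoepoxide. The chromene ring is then closed by RCM, and CH2OH is converted to vinyl (oxidation, then Wittig).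
4. Ring-forming order: chromene ring (Step 5) first, butenolide ring (Step 18) last.

Assumptions:
- Isoprene monoepoxide is bought as the racemate. Its stereocentre is lost on Pd ionisation, so it serves as an achiral π-allyl source.
- The (S,S)-Trost ligand is assumed to give the (R)-ether 9; if the antipode forms, use the (R,R)-ligand.
- The lipase is assumed to acylate the (S)-carbinol, leaving the (R)-alcohol.

## Route

**Step 1**
Reactants: 1 (2-methylbenzene-1,4-diol)
Product: 3 (2-methyl-4-[(triisopropylsilyl)oxy]phenol)
Conditions: TIPSCl (1.0 equiv), imidazole, DMF, 0 °C→rt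
Reagents that add atoms: 2, TIPSCl, CC(C)[Si](Cl)(C(C)C)C(C)C
Why: The OH para to the other oxygen and meta to the methyl is far less hindered than the OH flanked by the methyl, so bulky TIPSCl silylates it selectively (chemoselective mono-protection). The free OH next to the methyl becomes the chromene ring oxygen.

**Step 2**
Reactants: 3
Product: 5 (2-hydroxy-3-methyl-5-(TIPSO)benzaldehyde)
Conditions: MgCl2, Et3N, (CH2O)n, MeCN, 75 °C
Reagents that add atoms: 4, paraformaldehyde, C=O
Why: Casiraghi ortho-formylation proceeds through a magnesium phenoxide–formaldehyde chelate. Only one ortho position is free, and the para position is blocked by OTIPS.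

**Step 3**
Reactants: 5
Product: 7 (2-ethenyl-6-methyl-4-(TIPSO)phenol)
Conditions: Ph3PCH3Br, KOtBu (3 equiv), THF, 0 °C→rt
Reagents that add atoms: 6, methyltriphenylphosphonium bromide, C[P+](c1ccccc1)(c1ccccc1)c1ccccc1.[Br-]
Why: Wittig methylenation of the salicylaldehyde gives the o-vinylphenol needed for later RCM. The extra equivalent of base covers the acidic phenol, and the TIPS aryl ether is stable to KOtBu.

**Step 4**
Reactants: 7; 8 (2-methyl-2-vinyloxirane, commercial racemate)
Product: 9 ((R)-2-[2-ethenyl-6-methyl-4-(TIPSO)phenoxy]-2-methylbut-3-en-1-ol)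
Conditions: Pd2(dba)3·CHCl3 (2.5 mol%), (S,S)-Trost DACH-Ph ligand (7.5 mol%), CH2Cl2, rt
Reagents that add atoms: none (8 is the coupling partner)
Why: Pd-catalysed asymmetric allylic alkylation, run as a dynamic kinetic asymmetric transformation. Both epoxide enantiomers ionise to one π-allyl–Pd species carrying a pendant alkoxide. The chiral ligand controls phenoxide attack at the tertiary terminus, which sets the quaternary C–O stereocentre (R).

**Step 5**
Reactants: 9
Product: 10 ((R)-[2,8-dimethyl-6-(TIPSO)-2H-chromen-2-yl]methanol), plus ethylene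
Conditions: Grubbs II (5 mol%), CH2Cl2 (0.01 M), 40 °C
Reagents that add atoms: none
Why: Ring-closing metathesis of the aryl vinyl and the vinyl on the quaternary carbon forms the six-membered 2H-chromene. The quaternary stereocentre is not involved and is untouched.

**Step 6**
Reactants: 10
Product: 11 ((R)-2,8-dimethyl-6-(TIPSO)-2H-chromene-2-carbaldehyde)
Conditions: Dess–Martin periodinane, NaHCO3, CH2Cl2, 0 °C→rt
Reagents that add atoms: none
Why: Mild oxidation of the primary alcohol. The aldehyde has no α-H, so the adjacent quaternary centre cannot epimerise.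

**Step 7**
Reactants: 11
Product: 12 ((S)-2-ethenyl-2,8-dimethyl-6-(TIPSO)-2H-chromene)
Conditions: Ph3PCH3Br, KOtBu, THF, 0 °C
Reagents that add atoms: 6 (as in Step 3)
Why: Wittig methylenation of the non-enolisable aldehyde. The descriptor changes from R to S only through CIP priorities (the ring CH= now outranks the exocyclic group), not through any change in geometry. The product is acid-sensitive, so purify on Et3N-neutralised silica or use it crude.

**Step 8**
Reactants: 13 (acrolein); 14 (3-bromo-1-(trimethylsilyl)prop-1-yne)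
Product: 15 ((±)-6-(trimethylsilyl)hex-1-en-5-yn-3-ol)
Conditions: Zn dust, THF/sat. aq NH4Cl, 0 °C→rt
Reagents that add atoms: none (13 and 14 are the reactants)
Why: Barbier-type propargylation via a propargyl/allenylzinc species adds 1,2 to the aldehyde and gives the racemic homopropargylic alcohol. The TMS group favours the homopropargyl over the allenyl product.

**Step 9**
Reactants: 15; 16 (vinyl acetate)
Product: 17 ((R)-6-(trimethylsilyl)hex-1-en-5-yn-3-ol) and 18 ((S)-6-(trimethylsilyl)hex-1-en-5-yn-3-yl acetate), separated by chromatography; 18 is set aside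
Conditions: Burkholderia cepacia lipase (Amano PS-IM), vinyl acetate, MTBE, 25 °C, stop at ~50% conversion
Reagents that add atoms: 16, vinyl acetate, C=COC(C)=O (its acetyl group ends up in 18)
Why: Lipase (hydrolase) kinetic resolution by transesterification. The large TMS-propargyl group versus the small vinyl group gives strong enantiodiscrimination, so the (S)-carbinol is acylated and the (R)-alcohol 17 is recovered. This sets the future butenolide C5 stereocentre.

**Step 10**
Reactants: 17
Product: 19 ((R)-hex-1-en-5-yn-3-ol)
Conditions: K2CO3, MeOH, rt (keep as a solution; the product is volatile)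
Reagents that add atoms: none
Why: Methanolysis of the C(sp)–Si bond leaves the carbinol stereocentre untouched.

**Step 11**
Reactants: 19
Product: 22 ((3R,5E)-6-iodo-5-methylhexa-1,5-dien-3-ol)
Conditions: (i) Me3Al (3 equiv), Cp2ZrCl2 (20 mol%), CH2Cl2, rt; (ii) I2, THF, –30→0 °C
Reagents that add atoms: 20, Me3Al, C[Al](C)C; 21, I2, II
Why: Negishi Zr-catalysed carboalumination adds Me and Al syn across the terminal alkyne, giving the (E)-trisubstituted alkenylaluminium. The terminal alkene is far less reactive than the alkyne. Iodinolysis proceeds with retention, so the geometry is E, and the free OH is tolerated with excess Me3Al.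

**Step 12**
Reactants: 23 (triethyl phosphonoacetate); 24 (5-bromo-2-methylpent-2-ene)
Product: 25 (ethyl 2-(diethoxyphosphoryl)-6-methylhept-5-enoate)
Conditions: NaH, THF, 0→60 °C
Reagents that add atoms: none (23 and 24 are the reactants)
Why: SN2 alkylation of the stabilised phosphonate carbanion with the primary bromide.

**Step 13**
Reactants: 25
Product: 26 (ethyl 2-methylene-6-methylhept-5-enoate)
Conditions: 37% aq HCHO, K2CO3, THF/H2O, rt→50 °C
Reagents that add atoms: 4, formaldehyde, C=O
Why: Horner–Wadsworth–Emmons olefination with formaldehyde gives the α-alkylacrylate.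

**Step 14**
Reactants: 26
Product: 27 (2-methylene-6-methylhept-5-enoic acid)
Conditions: LiOH, THF/H2O, 0 °C→rt
Reagents that add atoms: lithium hydroxide, [Li+].[OH-]
Why: Saponification of the ester. No alcohol cosolvent is used, which avoids conjugate addition of alkoxide to the acrylate. The trisubstituted alkene is inert, and the acrylate is not attacked under these mild conditions.

**Step 15**
Reactants: 12
Product: 29 (B-alkyl-9-BBN: 9-[2-((2S)-2,8-dimethyl-6-(TIPSO)-2H-chromen-2-yl)ethyl]-9-BBN), not isolated
Conditions: 9-BBN (1.0 equiv, 0.5 M in THF), THF, rt, 4 h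
Reagents that add atoms: 28, 9-BBN, B1C2CCCC1CCC2
Why: Anti-Markovnikov hydroboration. 9-BBN reacts with the terminal vinyl group much faster than with the hindered cis-disubstituted ring alkene, giving the primary alkylborane. This builds the CH2CH2 unit.

**Step 16**
Reactants: 29; 22
Product: 30 ((3R,5E)-8-[(2S)-2,8-dimethyl-6-(TIPSO)-2H-chromen-2-yl]-5-methylocta-1,5-dien-3-ol)
Conditions: PdCl2(dppf)·CH2Cl2 (10 mol%), Cs2CO3, DMF/THF/H2O, rt
Reagents that add atoms: none (22 is the coupling partner)
Why: B-alkyl Suzuki–Miyaura coupling with retention of the alkene geometry gives the (E)-trisubstituted alkene. The carbinol and quaternary stereocentres are not affected.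

**Step 17**
Reactants: 30; 27
Product: 31 (acrylate ester of 30)
Conditions: EDC·HCl, DMAP (20 mol%), CH2Cl2, 0 °C→rt
Reagents that add atoms: none
Why: Steglich esterification with retention at the carbinol (no C–O cleavage).

**Step 18**
Reactants: 31
Product: 32 ((5R)-butenolide TIPS ether), plus ethylene
Conditions: Grubbs II (10 mol%), Ti(OiPr)4 (30 mol%), CH2Cl2 (3 mM), 40 °C
Reagents that add atoms: none
Why: RCM of the monosubstituted vinyl group with the 1,1-disubstituted acrylate forms the α-alkyl-γ-substituted butenolide. The γ stereocentre is carried through unchanged. The trisubstituted alkenes and the chromene alkene are far less reactive than the terminal vinyl and acrylate.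

**Step 19**
Reactants: 32
Product: 33 (tuberatolide B)
Conditions: TBAF/AcOH (1:1, 1.2 equiv), THF, 0 °C, N2
Reagents that add atoms: none
Why: Buffered fluoride removes the aryl silyl ether without basic epimerisation of the acidic butenolide γ-H. The free hydroquinone monoether is handled under inert gas.

## Compound list
1 | 2-methylbenzene-1,4-diol | Cc1cc(O)ccc1O | starting material
2 | triisopropylsilyl chloride | CC(C)[Si](Cl)(C(C)C)C(C)C | starting material
3 | 2-methyl-4-(TIPSO)phenol | Cc1cc(O[Si](C(C)C)(C(C)C)C(C)C)ccc1O | intermediate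
4 | formaldehyde (paraformaldehyde / aq. HCHO) | C=O | starting material
5 | 2-hydroxy-3-methyl-5-(TIPSO)benzaldehyde | O=Cc1cc(O[Si](C(C)C)(C(C)C)C(C)C)cc(C)c1O | intermediate
6 | methyltriphenylphosphonium bromide | C[P+](c1ccccc1)(c1ccccc1)c1ccccc1.[Br-] | starting material
7 | 2-ethenyl-6-methyl-4-(TIPSO)phenol | C=Cc1cc(O[Si](C(C)C)(C(C)C)C(C)C)cc(C)c1O | intermediate
8 | 2-methyl-2-vinyloxirane (racemic) | C=CC1(C)CO1 | starting material
9 | (R)-2-[2-ethenyl-6-methyl-4-(TIPSO)phenoxy]-2-methylbut-3-en-1-ol | OC[C@@](Oc1c(C=C)cc(O[Si](C(C)C)(C(C)C)C(C)C)cc1C)(C)C=C | intermediate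
10 | (R)-(2,8-dimethyl-6-(TIPSO)-2H-chromen-2-yl)methanol | OC[C@@]1(C)C=Cc2cc(O[Si](C(C)C)(C(C)C)C(C)C)cc(C)c2O1 | intermediate
11 | (R)-2,8-dimethyl-6-(TIPSO)-2H-chromene-2-carbaldehyde | O=C[C@@]1(C)C=Cc2cc(O[Si](C(C)C)(C(C)C)C(C)C)cc(C)c2O1 | intermediate
12 | (S)-2-ethenyl-2,8-dimethyl-6-(TIPSO)-2H-chromene | C=C[C@@]1(C)C=Cc2cc(O[Si](C(C)C)(C(C)C)C(C)C)cc(C)c2O1 | intermediate
13 | acrolein | C=CC=O | starting material
14 | 3-bromo-1-(trimethylsilyl)propyne | C[Si](C)(C)C#CCBr | starting material
15 | (±)-6-TMS-hex-1-en-5-yn-3-ol | C=CC(O)CC#C[Si](C)(C)C | intermediate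
16 | vinyl acetate | C=COC(C)=O | starting material
17 | (R)-6-TMS-hex-1-en-5-yn-3-ol | C=C[C@H](O)CC#C[Si](C)(C)C | intermediate
18 | (S)-6-TMS-hex-1-en-5-yn-3-yl acetate (resolution co-product, set aside, not carried forward) | C=C[C@@H](OC(C)=O)CC#C[Si](C)(C)C | intermediate
19 | (R)-hex-1-en-5-yn-3-ol | C=C[C@H](O)CC#C | intermediate
20 | trimethylaluminium | C[Al](C)C | starting material
21 | iodine | II | starting material
22 | (3R,5E)-6-iodo-5-methylhexa-1,5-dien-3-ol | C=C[C@H](O)C/C(C)=C/I | intermediate
23 | triethyl phosphonoacetate | CCOC(=O)CP(=O)(OCC)OCC | starting material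
24 | 5-bromo-2-methylpent-2-ene | CC(C)=CCCBr | starting material
25 | ethyl 2-(diethoxyphosphoryl)-6-methylhept-5-enoate | CCOC(=O)C(CCC=C(C)C)P(=O)(OCC)OCC | intermediate
26 | ethyl 2-methylene-6-methylhept-5-enoate | C=C(CCC=C(C)C)C(=O)OCC | intermediate
27 | 2-methylene-6-methylhept-5-enoic acid | C=C(CCC=C(C)C)C(=O)O | intermediate
28 | 9-borabicyclo[3.3.1]nonane (9-BBN) | B1C2CCCC1CCC2 | starting material
29 | B-alkyl-9-BBN from 12 | C(C[C@@]1(C)C=Cc2cc(O[Si](C(C)C)(C(C)C)C(C)C)cc(C)c2O1)B1C2CCCC1CCC2 | intermediate
30 | (3R,5E)-chromenyl octadienol | C=C[C@H](O)C/C(C)=C/CC[C@@]1(C)C=Cc2cc(O[Si](C(C)C)(C(C)C)C(C)C)cc(C)c2O1 | intermediate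
31 | acrylate ester of 30 | C=C[C@H](OC(=O)C(=C)CCC=C(C)C)C/C(C)=C/CC[C@@]1(C)C=Cc2cc(O[Si](C(C)C)(C(C)C)C(C)C)cc(C)c2O1 | intermediate
32 | tuberatolide B TIPS ether | CC(C)=CCCC1=C[C@@H](C/C(C)=C/CC[C@@]2(C)C=Cc3cc(O[Si](C(C)C)(C(C)C)C(C)C)cc(C)c3O2)OC1=O | intermediate
33 | tuberatolide B | CC(C)=CCCC1=C[C@@H](C/C(C)=C/CC[C@@]2(C)C=Cc3cc(O)cc(C)c3O2)OC1=O | target

## Totals
- Total steps: 19
- Longest linear sequence: 12 (Steps 1–7, then 15–19)
- Three steps most likely to fail:
  1. **Step 4 (Pd-AAA).** Branched (tertiary) versus linear regioselectivity, and ee, with a hindered 2,6-disubstituted o-vinylphenol. Fallback: run Steps 4–5 with achiral Pd/PPh3 to give racemic 10, acetylate it, and resolve by lipase-catalysed hydrolysis of the acetate, as for Trolox-type 2-hydroxymethylchromans.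
  2. **Steps 15–16 (hydroboration, then Suzuki).** The doubly allylic vinylchromene 12 is acid- and Pd-labile, and the ring alkene may compete for 9-BBN. Fallback: hydrozirconate 12 with Cp2Zr(H)Cl, transmetalate with ZnCl2, and couple with 22 under Pd(PPh3)4 (a neutral Zr/Zn Negishi coupling with no borane or aqueous base).
  3. **Step 18 (final RCM).** The substrate is polyolefinic, with an α-substituted acrylate and several trisubstituted alkenes. Fallback: reverse the order. Esterify 22 with 27, close the butenolide by RCM on that small vinyl-iodide fragment, then make the final C–C bond by the Zr/Zn Negishi coupling with 12.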